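**Retrosynthetic overview**
- The strategy rests on one feature of ring C (the pyranone): its bonds O1–C8a and C4–C4a end on the two adjacent ring-A carbons C8a and C4a. Ring A can therefore enter as an aryne that is attacked first by an enolate oxygen and then acylated by the neighbouring ester.
- Target ⇐ 8-O-methylation ⇐ 5,8-dihydroxy-3,7,2'-trimethoxyflavone ⇐ para-hydroxylation at C8 (Elbs) ⇐ 5-hydroxy-3,7,2'-trimethoxyflavone ⇐ selective 5-O-demethylation ⇐ 3,5,7,2'-tetramethoxyflavone.
- 3,5,7,2'-Tetramethoxyflavone ⇐ 3,5-dimethoxybenzyne (from its o-silylaryl triflate) + methyl 2-methoxy-3-(2-methoxyphenyl)-3-oxopropanoate, which already carries C2, C3–OMe, C4 and ring B.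
- Silyl triflate ⇐ 3,5-dimethoxyphenol by carbamate-directed ortho-silylation; β-ketoester ⇐ methyl methoxyacetate enolate + 2-methoxybenzoyl chloride (the acid chloride is chosen for a clean C-acylation).
- Ring order: rings A and B are bought; ring C is the only ring formed, in step 5.

Key step: step 5

Remark: the target has no stereocentre, so the request for a single enantiomer needs no stereocontrol; β-ketoester 12 is used as the racemate because its only stereocentre becomes sp2 in step 5.

Step 1
Reactants: 1 3,5-dimethoxyphenol
Product: 2 3,5-dimethoxyphenyl N-isopropylcarbamate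
Conditions: i-PrNCO, Et3N (cat.), CH2Cl2, rt
Reagents that add atoms: isopropyl isocyanate, CC(C)N=C=O
Why: Base-catalysed addition of the phenol to the isocyanate (carbamoylation) installs a strong ortho-directing group that can later be removed under mild base.

Step 2
Reactants: 2 3,5-dimethoxyphenyl N-isopropylcarbamate
Product: 6 3,5-dimethoxy-2-(trimethylsilyl)phenyl N-isopropylcarbamate, via N-TBS carbamate 3 (not isolated), via 2-lithio N-TBS carbamate 4 (not isolated), via C-TMS N-TBS carbamate 5 (not isolated)
Conditions: TBSOTf, TMEDA, Et2O, 0 °C to rt; n-BuLi, TMEDA, −78 °C; TMSCl, −78 °C to rt; aq. NaHSO4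
Reagents that add atoms: chlorotrimethylsilane, C[Si](C)(C)Cl
Why: After in situ N-silylation, directed ortho-metalation should occur at C2, where the O-carbamate (the stronger director) and a methoxy group cooperate, in preference to C4 between two methoxy groups; TMSCl traps the aryllithium and the N-silyl group is lost on acidic work-up.

Step 3
Reactants: 6 3,5-dimethoxy-2-(trimethylsilyl)phenyl N-isopropylcarbamate
Product: 8 3,5-dimethoxy-2-(trimethylsilyl)phenyl trifluoromethanesulfonate, via silyl phenol 7 (not isolated)
Conditions: Et2NH, DBU, MeCN, 40 °C; then PhNTf2, rt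
Reagents that add atoms: N-phenylbis(trifluoromethanesulfonimide), O=S(=O)(N(c1ccccc1)S(=O)(=O)C(F)(F)F)C(F)(F)F
Why: The N-monosubstituted carbamate is cleaved by E1cB loss of isopropyl isocyanate (scavenged by diethylamine as the urea) and the resulting phenoxide is triflated in the same pot, the established one-pot route to o-silylaryl triflates.

Step 4
Reactants: 9 methyl methoxyacetate; 10 2-methoxybenzoyl chloride
Product: 12 methyl 2-methoxy-3-(2-methoxyphenyl)-3-oxopropanoate (racemic), via lithium ester enolate 11 (not isolated)
Conditions: LDA (2.1 equiv), 9 (2.1 equiv), THF, −78 °C; then 10 (1.0 equiv), −78 to 0 °C; 1 M HCl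
Reagents that add atoms: none
Why: Claisen-type C-acylation of the preformed lithium ester enolate by the aroyl chloride, with the second equivalent of enolate taking up the acidic proton of the product so that the chloride is consumed cleanly.

Step 5
Reactants: 8 3,5-dimethoxy-2-(trimethylsilyl)phenyl trifluoromethanesulfonate; 12 methyl 2-methoxy-3-(2-methoxyphenyl)-3-oxopropanoate
Product: 15 3,5,7-trimethoxy-2-(2-methoxyphenyl)-4H-chromen-4-one (3,5,7,2'-tetramethoxyflavone), via 3,5-dimethoxybenzyne 13 (not isolated), via caesium enolate 14 (not isolated)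
Conditions: CsF (4 equiv), THF, 65 °C, 8 (1.5 equiv) added slowly to 12/CsF
Reagents that add atoms: none
Why: Proposed new method: CsF both unmasks 3,5-dimethoxybenzyne 13 from the silyl triflate and converts 12 into its caesium enolate 14; the ketone-derived enolate oxygen is expected to add to the aryne carbon remote from the flanking methoxy group (O1–C8a), and the aryl anion thus generated between the new aryl–oxygen bond and that methoxy group attacks the cis ester carbonyl and expels methoxide (C4–C4a). The closest known reaction types are the aryne–salicylate annulation to xanthones (phenoxide O-arylation followed by the same acyl substitution) and the aryne acyl-alkylation of β-ketoesters, which documents the competing C-arylation. Ring C is closed by a 6-exo-trig addition–elimination of the aryl anion on the ester; no stereocentre is formed and the α-stereocentre of racemic 12 is erased. Site selectivity on the aryne rests on the bond-angle distortion and inductive effect of the 3-methoxy group, which direct nucleophiles to C1 of 3-alkoxyarynes and so place the carbonyl peri to the future C5 oxygen. O- over C-arylation is the unproven selectivity: it is counted on because the enolate carbon is tetrasubstituted and shielded by the twisted ortho-methoxybenzoyl group, so that C-attack would have to build an aryl-bearing quaternary centre, while the loosely paired caesium enolate in THF keeps its charge on oxygen. The cis relation of ester and enolate oxygen needed for closure is the sterically preferred enolate geometry (aryl cis to the small methoxy group), and THF with slow addition of 8 should limit protonation of the aryl anion and aryne self-reaction.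

Step 6
Reactants: 15 3,5,7-trimethoxy-2-(2-methoxyphenyl)-4H-chromen-4-one
Product: 16 5-hydroxy-3,7-dimethoxy-2-(2-methoxyphenyl)-4H-chromen-4-one
Conditions: AlCl3 (5 equiv), MeCN, 60 °C; then 2 M HCl, 60 °C
Reagents that add atoms: none
Why: The Lewis acid binds C4=O and the peri 5-methoxy oxygen in a six-membered chelate, so chloride should cleave only this methyl ether (selective 5-O-demethylation of polymethoxyflavones), leaving the 3-methoxy group (weaker five-membered chelate) and the 7- and 2'-methoxy groups intact.

Step 7
Reactants: 16 5-hydroxy-3,7-dimethoxy-2-(2-methoxyphenyl)-4H-chromen-4-one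
Product: 18 5,8-dihydroxy-3,7-dimethoxy-2-(2-methoxyphenyl)-4H-chromen-4-one, via 8-sulfate potassium salt 17 (not isolated)
Conditions: K2S2O8, aq. KOH, pyridine, 15–20 °C; acidify to pH 5, remove unchanged 16; then conc. HCl, Na2SO3, 90 °C
Reagents that add atoms: potassium peroxydisulfate, [K+].[K+].[O-]S(=O)(=O)OOS(=O)(=O)[O-]
Why: Elbs persulfate oxidation, in which the 5-phenolate attacks the peroxide oxygen through its only free para carbon (C8) to give the aryl sulfate that acid then hydrolyses to the quinol, the classical conversion of 5-hydroxyflavones into 5,8-dihydroxyflavones.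

Step 8
Reactants: 18 5,8-dihydroxy-3,7-dimethoxy-2-(2-methoxyphenyl)-4H-chromen-4-one
Product: 19 5-hydroxy-3,7,8-trimethoxy-2-(2-methoxyphenyl)-4H-chromen-4-one (5-hydroxy-3,7,8,2'-tetramethoxyflavone)
Conditions: Me2SO4 (1.05 equiv), K2CO3, acetone, reflux, under Ar
Reagents that add atoms: dimethyl sulfate, COS(=O)(=O)OC
Why: Williamson partial methylation, in which the 5-hydroxyl, tied up in the hydrogen bond to C4=O, is far less acidic and nucleophilic than the free 8-hydroxyl, so one equivalent of reagent should stop at the 8-methyl ether; argon keeps the quinol from oxidising.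

**Compound list**
1 | 3,5-dimethoxyphenol | COc1cc(O)cc(OC)c1 | starting material
2 | 3,5-dimethoxyphenyl N-isopropylcarbamate | COc1cc(OC)cc(OC(=O)NC(C)C)c1 | intermediate
3 | 3,5-dimethoxyphenyl N-(tert-butyldimethylsilyl)-N-isopropylcarbamate | COc1cc(OC)cc(OC(=O)N(C(C)C)[Si](C)(C)C(C)(C)C)c1 | intermediate
4 | 2-lithio-3,5-dimethoxyphenyl N-(tert-butyldimethylsilyl)-N-isopropylcarbamate | [Li]c1c(OC)cc(OC)cc1OC(=O)N(C(C)C)[Si](C)(C)C(C)(C)C | intermediate
5 | 3,5-dimethoxy-2-(trimethylsilyl)phenyl N-(tert-butyldimethylsilyl)-N-isopropylcarbamate | COc1cc(OC)c([Si](C)(C)C)c(OC(=O)N(C(C)C)[Si](C)(C)C(C)(C)C)c1 | intermediate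
6 | 3,5-dimethoxy-2-(trimethylsilyl)phenyl N-isopropylcarbamate | COc1cc(OC)c([Si](C)(C)C)c(OC(=O)NC(C)C)c1 | intermediate
7 | 3,5-dimethoxy-2-(trimethylsilyl)phenol (formed as its DBU salt) | COc1cc(O)c([Si](C)(C)C)c(OC)c1 | intermediate
8 | 3,5-dimethoxy-2-(trimethylsilyl)phenyl trifluoromethanesulfonate | COc1cc(OC)c([Si](C)(C)C)c(OS(=O)(=O)C(F)(F)F)c1 | intermediate
9 | methyl methoxyacetate | COCC(=O)OC | starting material
10 | 2-methoxybenzoyl chloride | COc1ccccc1C(=O)Cl | starting material
11 | lithium enolate of methyl methoxyacetate | COC=C(O[Li])OC | intermediate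
12 | methyl 2-methoxy-3-(2-methoxyphenyl)-3-oxopropanoate (racemic) | COC(=O)C(OC)C(=O)c1ccccc1OC | intermediate
13 | 3,5-dimethoxybenzyne | COC1=CC(OC)=CC#C1 | intermediate
14 | caesium enolate of 12 (ester cis to the enolate oxygen) | [Cs+].COC(=O)/C(OC)=C(\[O-])c1ccccc1OC | intermediate
15 | 3,5,7-trimethoxy-2-(2-methoxyphenyl)-4H-chromen-4-one | COc1ccccc1-c1oc2cc(OC)cc(OC)c2c(=O)c1OC | intermediate
16 | 5-hydroxy-3,7-dimethoxy-2-(2-methoxyphenyl)-4H-chromen-4-one | COc1ccccc1-c1oc2cc(OC)cc(O)c2c(=O)c1OC | intermediate
17 | potassium 5-hydroxy-3,7-dimethoxy-2-(2-methoxyphenyl)-4-oxo-4H-chromen-8-yl sulfate | [K+].COc1ccccc1-c1oc2c(OS(=O)(=O)[O-])c(OC)cc(O)c2c(=O)c1OC | intermediate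
18 | 5,8-dihydroxy-3,7-dimethoxy-2-(2-methoxyphenyl)-4H-chromen-4-one | COc1ccccc1-c1oc2c(O)c(OC)cc(O)c2c(=O)c1OC | intermediate
19 | 5-hydroxy-3,7,8-trimethoxy-2-(2-methoxyphenyl)-4H-chromen-4-one | COc1ccccc1-c1oc2c(OC)c(OC)cc(O)c2c(=O)c1OC | target

**Step count**
Total: 8 steps. Longest linear sequence: 7 steps (steps 1, 2, 3, 5, 6, 7, 8); the β-ketoester branch (step 4) joins at step 5.

**Steps most likely to fail**

Step 5 (proposed new method). The enolate may react through carbon, after which the aryl anion adds to the ketone and the C–C bond is cleaved (acyl-alkylation), so that no pyranone forms. The aryl anion may also be protonated before it reaches the ester, leaving an open aryl enol ether. The fallback builds ring C by the Baker–Venkataraman sequence and needs no aryne; it sets out from 1 and 10 and comes back at 15. BF3·OEt2-mediated acylation of 1 with methoxyacetyl chloride (ester formation and Fries shift to the chelated ortho-hydroxy ketone) should give 1-(2-hydroxy-4,6-dimethoxyphenyl)-2-methoxyethan-1-one F1. Esterification with 10 in pyridine should give 3,5-dimethoxy-2-(methoxyacetyl)phenyl 2-methoxybenzoate F2. Base-induced acyl migration (KOH, pyridine, 50 °C) should give 1-(2-hydroxy-4,6-dimethoxyphenyl)-2-methoxy-3-(2-methoxyphenyl)propane-1,3-dione F3. Cyclodehydration (H2SO4, AcOH, 100 °C) should then give 15.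

Step 7. The persulfate oxidation typically stops at partial conversion, and radical side-oxidation of the electron-rich phenolate or further oxidation of the quinol can erode the material. The fallback brings in the C8 oxygen by halogenation and copper-mediated methoxylation; it sets out from 15 and comes back at 19, bypassing steps 6 and 8. Iodination of 15 (NIS, cat. TFA, MeCN, rt) is expected at C8, the position that 5,7-di-O-methylflavones offer to electrophiles, giving 8-iodo-3,5,7-trimethoxy-2-(2-methoxyphenyl)-4H-chromen-4-one F4. Chelation-controlled 5-O-demethylation (BCl3, CH2Cl2, 0 °C) should give 5-hydroxy-8-iodo-3,7-dimethoxy-2-(2-methoxyphenyl)-4H-chromen-4-one F5. Ullmann-type methoxylation (NaOMe, CuBr, MeOH–DMF, 110 °C) should then give 19.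

Step 8. The quinol may oxidise to the 5,8-quinone under basic conditions, and methylation may run on to the 5,8-dimethyl ether. The fallback gives up differentiation at the alkylation stage; it sets out from 18 and comes back at 19. Exhaustive methylation (excess Me2SO4, K2CO3, acetone, reflux) should give 3,5,7,8-tetramethoxy-2-(2-methoxyphenyl)-4H-chromen-4-one F6. Chelation-controlled cleavage of the 5-methyl ether (AlCl3, MeCN, 60 °C; then dilute HCl) should then give 19.

**Further compounds**
F1 | step 5 | 1-(2-hydroxy-4,6-dimethoxyphenyl)-2-methoxyethan-1-one | COCC(=O)c1c(O)cc(OC)cc1OC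
F2 | step 5 | 3,5-dimethoxy-2-(methoxyacetyl)phenyl 2-methoxybenzoate | COCC(=O)c1c(OC(=O)c2ccccc2OC)cc(OC)cc1OC
F3 | step 5 | 1-(2-hydroxy-4,6-dimethoxyphenyl)-2-methoxy-3-(2-methoxyphenyl)propane-1,3-dione | COc1ccccc1C(=O)C(OC)C(=O)c1c(O)cc(OC)cc1OC
F4 | step 7 | 8-iodo-3,5,7-trimethoxy-2-(2-methoxyphenyl)-4H-chromen-4-one | COc1ccccc1-c1oc2c(I)c(OC)cc(OC)c2c(=O)c1OC
F5 | step 7 | 5-hydroxy-8-iodo-3,7-dimethoxy-2-(2-methoxyphenyl)-4H-chromen-4-one | COc1ccccc1-c1oc2c(I)c(OC)cc(O)c2c(=O)c1OC
F6 | step 8 | 3,5,7,8-tetramethoxy-2-(2-methoxyphenyl)-4H-chromen-4-one | COc1ccccc1-c1oc2c(OC)c(OC)cc(OC)c2c(=O)c1OC
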